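Slowness is what you see first: in the ochre run the electrophile falls to 72.7% by 0.500 min, then needs until 2.50 min to reach 60.1%.

| flask | electrophile | nucleophile | free base | protic impurity | remark | time |
|---|---|---|---|---|---|---|
| ochre | 1 mM | 0.95 equiv | 2 equiv | 1.4 mM | run made earlier |  |
| green | 1 mM | 0.95 equiv | 2 equiv | 2.2 mM | run made earlier |  |
| flask | 1.0 mM | 0.950 equiv | 2.00 equiv | 1.00 mM |  | 2.5 min |

| run | time / min | electrophile / % | target / % |
|---|---|---|---|
| ochre | 0.167 | 80.5 | 19.3 |
| ochre | 0.500 | 72.7 | 26.4 |
| ochre | 0.833 | 69.6 | 28.4 |
| ochre | 1.33 | 66.3 | 30.7 |
| ochre | 2.00 | 63.4 | 31.5 |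
| ochre | 2.50 | 60.1 | 35.7 |
| green | 0.417 | 79.0 | 22.9 |
| green | 0.833 | 75.1 | 23.4 |
| green | 1.33 | 73.0 | 24.9 |
| green | 1.50 | 73.0 | 26.1 |
| green | 2.00 | 70.2 | 24.7 |
| green | 2.50 | 71.1 | 26.3 |

(readings scatter by 1 percentage point)

1. part of the electrophile that has reacted at 2.5 min
2. share of the unused nucleophile that is free and not bound as protonated nucleophile, at 2.5 min

- steps under discussion: electrophile + nucleophile -> acid set free + target; nucleophile + acid set free <-> protonated nucleophile; acid set free + free base <-> salt of the base; nucleophile + protic impurity -> quenched reagent; acid set free + target -> side product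
- the earlier runs do not show how much of nucleophile is bound; that part of a forecast is a guess

Build the flask one step at a time. With the main step alone, one nucleophile takes one electrophile, so the nucleophile, the limiting reagent at 0.950 equiv, sets the ceiling. Yet by 2.50 min the ochre run has reacted 39.9% and the green run 28.9%.

Now add the quench by protic impurity. Both steps take nucleophile, and if each is first order in its partners, c(nucleophile) cancels from their ratio. Book the charged nucleophile minus the reacted electrophile as impurity lost, as if no nucleophile stood in either run at that time, which is my assumption. The ratio of logarithms then reads 0.982 for ochre and 1.05 for green. Their mean, 1.01, is my selectivity factor S: the logarithm of the fraction of impurity left over that of the fraction of electrophile left.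

With S read near one, I take both to lose about the same fraction, so the nucleophile divides as c(electrophile) to S·c(protic impurity). Control passes to the impurity where these two cross, and this flask sits at the crossing. So I estimate the cap of this flask at 47.1%, half of the nucleophile.

Then the rest. I take protonated nucleophile to return through the free base, delaying the approach to the cap without lowering it. Acid set free attacks target, not electrophile. So I expect a value just under the cap, and the free share I cannot read.

The forecast gave 46% and 25%: “The slow tail suggests a bound reservoir feeding out through the base”.

The flask gives 43.6% and 41.2%, so the two part on the free share, by 16 percentage points.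

    electrophile + nucleophile → acid set free + target (k = 37.0 L mol⁻¹ s⁻¹)
    nucleophile + acid set free ⇌ protonated nucleophile, settled at all times (K = 5.60 × 10⁵ L mol⁻¹)
    acid set free + free base ⇌ salt of the base (K = 2.60 × 10⁶ L mol⁻¹, k = 310 L mol⁻¹ s⁻¹)
    nucleophile + protic impurity → quenched reagent (k = 38.0 L mol⁻¹ s⁻¹)
    acid set free + target → side product (k = 270 L mol⁻¹ s⁻¹)

This flask stands 3.5 points under the cap, with 0.0409 mM of protonated nucleophile at 2.50 min, and reads 47.0% at 25.0 min. Raise the electrophile to 2.5 mM, equivalents held. That neighbouring flask lies past the crossing, with S·c(protic impurity) below c(electrophile), and the same reckoning puts its cap at 67.6%. It gives 62.8% at 2.5 min, with target at 52.0% and side product at 10.8%.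

All runs were generated by integration from invented constants, noise included.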